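**Retrosynthetic overview**
- Target ⇐ one acidolysis of a tris(tert-butyl)-protected ester (two aryl tert-butyl carbonates, one tert-butyl ester).
- C7–O ester bond and the C7 stereocentre together ⇐ dearomatising, enantioselective acyloxylation of a planar 8-hydroxy-6H-isochromen-6-one (2-benzopyrylium anhydrobase) by a chiral aryl-λ3-iodane that carries the protected orsellinate as its ligand.
- Pyran ring ⇐ gold-catalysed 6-endo cycloisomerisation of an o-alkynylbenzaldehyde in the same flask. Ring order: benzene ring bought, pyran ring closed second, benzene ring dearomatised last.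
- Alkynylbenzaldehyde ⇐ desilylative Sonogashira coupling of 6-bromo-2,4-dihydroxy-3-methylbenzaldehyde with a silyl enynoate (Horner–Wadsworth–Emmons from 3-(trimethylsilyl)propynal).
- Bromide ⇐ 2,6-dimethoxytoluene by meta C–H borylation/bromination, Rieche formylation and BBr3; acid ligand ⇐ orsellinic acid and Boc2O.

Iodoarene 12 is used as the enantiomer that gives the (7S) ester; the sense of induction of this new ligand transfer must be checked on the first run.

**Step 1**
Reactants: 1 2,6-dimethoxytoluene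
Product: 3 5-bromo-1,3-dimethoxy-2-methylbenzene, via aryl pinacolboronate 2 (not isolated)
Conditions: [Ir(OMe)(cod)]2 (1 mol %), dtbpy (2 mol %), B2pin2 (0.6 equiv), THF, 80 °C; then CuBr2 (3 equiv), MeOH/H2O 1:1, 80 °C
Reagents that add atoms: bis(pinacolato)diboron, CC1(C)OB(OC1(C)C)B1OC(C)(C)C(C)(C)O1 (boryl group of intermediate 2 only); CuBr2, [Cu+2].[Br-].[Br-] (bromine of 3)
Why: Iridium-catalysed C–H borylation is sterically governed and takes the only C–H without an ortho neighbour (meta to both methoxy groups, a site electrophilic bromination cannot reach), and the crude boronate undergoes copper-mediated bromodeboronation in the same pot.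

**Step 2**
Reactants: 3 5-bromo-1,3-dimethoxy-2-methylbenzene
Product: 4 6-bromo-2,4-dimethoxy-3-methylbenzaldehyde
Conditions: Cl2CHOMe (1.3 equiv), TiCl4 (2.2 equiv), CH2Cl2, −78 → 0 °C; aq HCl work-up
Reagents that add atoms: dichloromethyl methyl ether, COC(Cl)Cl; water, O
Why: Rieche formylation, in which the two free ring positions are equivalent (each ortho to one methoxy and para to the other), so only one aldehyde can form.

**Step 3**
Reactants: 4 6-bromo-2,4-dimethoxy-3-methylbenzaldehyde
Product: 5 6-bromo-2,4-dihydroxy-3-methylbenzaldehyde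
Conditions: BBr3 (4 equiv), CH2Cl2, −78 °C → rt; H2O
Reagents that add atoms: none
Why: Lewis-acid cleavage of both aryl methyl ethers by BBr3 (the ortho one assisted by chelation to the formyl group), which leaves the aryl bromide and the aldehyde intact.

**Step 4**
Reactants: 6 3-(trimethylsilyl)prop-2-ynal; 7 tert-butyl 2-(diethoxyphosphoryl)acetate
Product: 8 tert-butyl (E)-5-(trimethylsilyl)pent-2-en-4-ynoate
Conditions: 7, NaH, THF, 0 °C; then 6, −78 → 0 °C
Reagents that add atoms: none
Why: Horner–Wadsworth–Emmons olefination with a stabilised phosphonate anion gives the (E)-enoate, and the silyl alkyne survives the anhydrous conditions.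

**Step 5**
Reactants: 5 6-bromo-2,4-dihydroxy-3-methylbenzaldehyde; 8 tert-butyl (E)-5-(trimethylsilyl)pent-2-en-4-ynoate
Product: 9 tert-butyl (E)-5-(2-formyl-3,5-dihydroxy-4-methylphenyl)pent-2-en-4-ynoate
Conditions: Pd(PPh3)4 (5 mol %), CuI (10 mol %), CsF (3 equiv), DMF, 60 °C
Reagents that add atoms: none
Why: Desilylative Sonogashira coupling, in which fluoride turns the alkynylsilane into the copper acetylide in situ so the labile terminal enynoate never accumulates, while the ortho-formyl group speeds oxidative addition of the aryl bromide.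

**Step 6**
Reactants: 10 orsellinic acid (2,4-dihydroxy-6-methylbenzoic acid)
Product: 11 2,4-bis[(tert-butoxycarbonyl)oxy]-6-methylbenzoic acid
Conditions: Boc2O (3.3 equiv), i-Pr2NEt, DMAP (10 mol %), THF, 0 °C → rt; then aq NaHCO3, rt, 1 h; KHSO4 to pH 3
Reagents that add atoms: di-tert-butyl dicarbonate, CC(C)(C)OC(=O)OC(=O)OC(C)(C)C
Why: DMAP-catalysed O-acylation converts both phenols into tert-butyl carbonates, while the di-ortho-substituted carboxyl group only reaches a mixed anhydride that the bicarbonate work-up hydrolyses back to the acid.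

**Step 7**
Reactants: 9 tert-butyl (E)-5-(2-formyl-3,5-dihydroxy-4-methylphenyl)pent-2-en-4-ynoate; 11 2,4-bis[(tert-butoxycarbonyl)oxy]-6-methylbenzoic acid; 12 2,2'-[(2-iodo-1,3-phenylene)bis(oxy)]bis[N-(2,4,6-trimethylphenyl)propanamide]
Product: 15 tert-butyl (E)-3-[(7S)-7-({2,4-bis[(tert-butoxycarbonyl)oxy]-6-methylbenzoyl}oxy)-7-methyl-6,8-dioxo-7,8-dihydro-6H-isochromen-3-yl]prop-2-enoate, via anhydrobase 13 (not isolated), via bis(aroyloxy)iodane 14 (not isolated)
Conditions: 9, Ph3PAuNTf2 (3 mol %), ClCH2CH2Cl/(CF3)2CHOH 4:1, rt, 1 h (gives 13); separately 12 (1.2 equiv, enantiomer chosen for the (7S) ester), AcOOH/AcOH, CH2Cl2, 30 °C, evaporate, then 11 (2.5 equiv), PhMe, 40 °C, AcOH stripped in vacuo three times (gives 14); 14 in CH2Cl2 added to 13 at −40 °C, then −20 °C, 12 h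
Reagents that add atoms: none
Why: Proposed new method: monovalent gold activates the alkyne for 6-endo attack of the formyl oxygen and a phenolic proton releases the metal to give the planar anhydrobase 13, a vinylogous 2-methyl-1,3-dione enol whose O8 (or O6) displaces one aroate on the trivalent iodine of 14, after which an aroate is delivered to C7 (the only carbon flanked by both oxygens) as the aryl–iodine unit leaves as iodoarene 12, so the ester bond and the stereocentre form together with the face chosen by the C2-symmetric lactamide arms folded over iodine through N–H···O hydrogen bonds; the closest known reaction types are the Wessely acyloxylation of 6,8-dihydroxy-2-benzopyrylium salts with Pb(OAc)4 to racemic 7-acetoxyazaphilones and the enantioselective Kita dearomatising spirolactonisation with the same chiral aryl-λ3-iodanes.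

**Step 8**
Reactants: 15 tert-butyl (E)-3-[(7S)-7-({2,4-bis[(tert-butoxycarbonyl)oxy]-6-methylbenzoyl}oxy)-7-methyl-6,8-dioxo-7,8-dihydro-6H-isochromen-3-yl]prop-2-enoate
Product: 16 (S)-mitorubrinic acid, (E)-3-[(7S)-7-[(2,4-dihydroxy-6-methylbenzoyl)oxy]-7-methyl-6,8-dioxo-7,8-dihydro-6H-isochromen-3-yl]prop-2-enoic acid
Conditions: CF3CO2H/CH2Cl2 1:4, 0 °C → rt, 2 h
Reagents that add atoms: none
Why: Acidolysis (E1 loss of the tert-butyl cation) removes both aryl carbonates and the tert-butyl ester at once, while the C7 ester cannot ionise (its cation would sit between two carbonyls) and the quaternary stereocentre has no α-hydrogen to epimerise.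

**Compound list**
1 | 2,6-dimethoxytoluene | COc1cccc(OC)c1C | starting material
2 | 2-(3,5-dimethoxy-4-methylphenyl)-4,4,5,5-tetramethyl-1,3,2-dioxaborolane | COc1cc(B2OC(C)(C)C(C)(C)O2)cc(OC)c1C | intermediate
3 | 5-bromo-1,3-dimethoxy-2-methylbenzene | COc1cc(Br)cc(OC)c1C | intermediate
4 | 6-bromo-2,4-dimethoxy-3-methylbenzaldehyde | COc1cc(Br)c(C=O)c(OC)c1C | intermediate
5 | 6-bromo-2,4-dihydroxy-3-methylbenzaldehyde | Oc1cc(Br)c(C=O)c(O)c1C | intermediate
6 | 3-(trimethylsilyl)prop-2-ynal | C[Si](C)(C)C#CC=O | starting material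
7 | tert-butyl 2-(diethoxyphosphoryl)acetate | CCOP(=O)(OCC)CC(=O)OC(C)(C)C | starting material
8 | tert-butyl (E)-5-(trimethylsilyl)pent-2-en-4-ynoate | C[Si](C)(C)C#C/C=C/C(=O)OC(C)(C)C | intermediate
9 | tert-butyl (E)-5-(2-formyl-3,5-dihydroxy-4-methylphenyl)pent-2-en-4-ynoate | Cc1c(O)cc(C#C/C=C/C(=O)OC(C)(C)C)c(C=O)c1O | intermediate
10 | orsellinic acid (2,4-dihydroxy-6-methylbenzoic acid) | Cc1cc(O)cc(O)c1C(=O)O | starting material
11 | 2,4-bis[(tert-butoxycarbonyl)oxy]-6-methylbenzoic acid | Cc1cc(OC(=O)OC(C)(C)C)cc(OC(=O)OC(C)(C)C)c1C(=O)O | intermediate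
12 | 2,2'-[(2-iodo-1,3-phenylene)bis(oxy)]bis[N-(2,4,6-trimethylphenyl)propanamide] (C2-symmetric, one enantiomer; the SMILES of 12 and 14 omit its configuration) | CC(Oc1cccc(OC(C)C(=O)Nc2c(C)cc(C)cc2C)c1I)C(=O)Nc1c(C)cc(C)cc1C | starting material
13 | tert-butyl (E)-3-(8-hydroxy-7-methyl-6-oxo-6H-isochromen-3-yl)prop-2-enoate (anhydrobase; the 6-hydroxy-8-oxo tautomer is equivalent) | CC1=C(O)C2=COC(/C=C/C(=O)OC(C)(C)C)=CC2=CC1=O | intermediate
14 | aryl-λ3-iodane of 12 carrying two 2,4-bis[(tert-butoxycarbonyl)oxy]-6-methylbenzoate ligands on iodine | CC(Oc1cccc(OC(C)C(=O)Nc2c(C)cc(C)cc2C)c1I(OC(=O)c1c(C)cc(OC(=O)OC(C)(C)C)cc1OC(=O)OC(C)(C)C)OC(=O)c1c(C)cc(OC(=O)OC(C)(C)C)cc1OC(=O)OC(C)(C)C)C(=O)Nc1c(C)cc(C)cc1C | intermediate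
15 | tert-butyl (E)-3-[(7S)-7-({2,4-bis[(tert-butoxycarbonyl)oxy]-6-methylbenzoyl}oxy)-7-methyl-6,8-dioxo-7,8-dihydro-6H-isochromen-3-yl]prop-2-enoate | Cc1cc(OC(=O)OC(C)(C)C)cc(OC(=O)OC(C)(C)C)c1C(=O)O[C@@]1(C)C(=O)C=C2C=C(/C=C/C(=O)OC(C)(C)C)OC=C2C1=O | intermediate
16 | (S)-mitorubrinic acid | Cc1cc(O)cc(O)c1C(=O)O[C@@]1(C)C(=O)C=C2C=C(/C=C/C(=O)O)OC=C2C1=O | target

**Step count:** 8 steps in total. Longest linear sequence: 6 steps (steps 1, 2, 3, 5, 7, 8 from 2,6-dimethoxytoluene).

**Steps most likely to fail**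

Step 7 carries the most risk. The gold cyclisation is run without strong acid, a hindered aroate must be transferred to a fully substituted carbon, and the level and sense of induction of an intermolecular ligand transfer are untested. The fallback separates oxygenation from acylation and sets out from 9. Copper–dioxygen hydroxylative dearomatisation ([Cu(MeCN)4]PF6, (+)-sparteine, i-Pr2NEt, DMAP, O2, CH2Cl2, −78 → −10 °C) uses the enantiomer of the diamine that leads to the 7R series. It gives tert-butyl (E)-5-[(4S)-2-formyl-4,5-dihydroxy-4-methyl-3-oxocyclohexa-1,5-dien-1-yl]pent-2-en-4-ynoate F1. This is cycloisomerised with KH2PO4/K2HPO4 buffer in MeCN to tert-butyl (E)-3-[(7S)-7-hydroxy-7-methyl-6,8-dioxo-7,8-dihydro-6H-isochromen-3-yl]prop-2-enoate F2. The tertiary alcohol is then acylated (Et3N, DMAP, CH2Cl2) with 2,4-bis[(tert-butoxycarbonyl)oxy]-6-methylbenzoyl chloride F3, made from 11 with 1-chloro-N,N,2-trimethylprop-1-en-1-amine. The sequence comes back to the route at 15.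

Step 5 is the second risk. The bromide is an electron-rich phenoxide under the conditions, and copper with fluoride at 60 °C may cyclise or degrade the free-phenol alkynylbenzaldehyde. The fallback masks the phenols and couples an isolated terminal alkyne under mild amine conditions; it sets out from 5 and 8. Bromide 5 is acetylated (Ac2O, pyridine) to 5-bromo-4-formyl-2-methyl-1,3-phenylene diacetate F4. Silane 8 is desilylated (Bu4NF, AcOH, THF, 0 °C) to tert-butyl (E)-pent-2-en-4-ynoate F5. The two are joined (PdCl2(PPh3)2, CuI, Et3N, THF, rt) to give 5-[(E)-5-tert-butoxy-5-oxopent-3-en-1-yn-1-yl]-4-formyl-2-methyl-1,3-phenylene diacetate F6. Brief methanolysis (cat. K2CO3, MeOH, 0 °C) removes the acetates and comes back to the route at 9.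

Step 6 is the third risk. The chelated 2-hydroxyl may acylate incompletely, and the free carboxyl group may be consumed as a tert-butyl ester or anhydride. The fallback blocks the acid first and sets out from 10. Carboxylate alkylation (BnBr, KHCO3, DMF) gives benzyl 2,4-dihydroxy-6-methylbenzoate F7. Boc2O with DMAP in MeCN gives benzyl 2,4-bis[(tert-butoxycarbonyl)oxy]-6-methylbenzoate F8. Hydrogenolysis (H2, Pd/C, EtOAc) comes back to the route at 11.

**Further compounds**
F1 | step 7 | tert-butyl (E)-5-[(4S)-2-formyl-4,5-dihydroxy-4-methyl-3-oxocyclohexa-1,5-dien-1-yl]pent-2-en-4-ynoate | O=CC1=C(C#C/C=C/C(=O)OC(C)(C)C)C=C(O)[C@](C)(O)C1=O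
F2 | step 7 | tert-butyl (E)-3-[(7S)-7-hydroxy-7-methyl-6,8-dioxo-7,8-dihydro-6H-isochromen-3-yl]prop-2-enoate | O[C@@]1(C)C(=O)C=C2C=C(/C=C/C(=O)OC(C)(C)C)OC=C2C1=O
F3 | step 7 | 2,4-bis[(tert-butoxycarbonyl)oxy]-6-methylbenzoyl chloride | Cc1cc(OC(=O)OC(C)(C)C)cc(OC(=O)OC(C)(C)C)c1C(Cl)=O
F4 | step 5 | 5-bromo-4-formyl-2-methyl-1,3-phenylene diacetate | CC(=O)Oc1cc(Br)c(C=O)c(OC(C)=O)c1C
F5 | step 5 | tert-butyl (E)-pent-2-en-4-ynoate | C#C/C=C/C(=O)OC(C)(C)C
F6 | step 5 | 5-[(E)-5-tert-butoxy-5-oxopent-3-en-1-yn-1-yl]-4-formyl-2-methyl-1,3-phenylene diacetate | CC(=O)Oc1cc(C#C/C=C/C(=O)OC(C)(C)C)c(C=O)c(OC(C)=O)c1C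
F7 | step 6 | benzyl 2,4-dihydroxy-6-methylbenzoate | Cc1cc(O)cc(O)c1C(=O)OCc1ccccc1
F8 | step 6 | benzyl 2,4-bis[(tert-butoxycarbonyl)oxy]-6-methylbenzoate | Cc1cc(OC(=O)OC(C)(C)C)cc(OC(=O)OC(C)(C)C)c1C(=O)OCc1ccccc1
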